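The route rests on disconnecting the cyclohexanone ring B at two bonds: ketone carbon to arene (C1–C8a of the tetralone) and CH2 to the isopropenyl-bearing CH (C2–C3). The CH2–C=O unit is read as a ketene and the isopropenyl group as the footprint of an allylic transposition. An (E)-allyl ethynyl ether, made in situ from a dichlorovinyl ether, should undergo [3,3]-sigmatropic rearrangement to a ketene, which acylates the dimethoxyarene. One operation forms both bonds, ring B, the isopropenyl group and the tertiary stereocentre, relayed from a catalytically set quaternary centre. The third phenol is added last by quinone formation and reduction.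

Key step: step 7

Remark: aldehyde 1 is assumed to be purchasable (it is a known intermediate of tapinarof manufacture).
Remark: the phosphoric acid in step 3 is defined as the enantiomer that delivers the (S)-aldehyde 7.

Step 1
Reactants: 1 4-isopropyl-3,5-dimethoxybenzaldehyde; 2 methyltriphenylphosphonium bromide
Product: 3 5-ethenyl-2-isopropyl-1,3-dimethoxybenzene
Conditions: KOtBu, THF, 0 °C to rt
Reagents that add atoms: methyltriphenylphosphonium bromide (2), C[P+](c1ccccc1)(c1ccccc1)c1ccccc1.[Br-]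
Why: Wittig methylenation of an unhindered, electron-rich benzaldehyde with the non-stabilised ylide is reliable and has no competing pathway.

Step 2
Reactants: 3 5-ethenyl-2-isopropyl-1,3-dimethoxybenzene; 4 carbon monoxide
Product: 5 rac-2-(4-isopropyl-3,5-dimethoxyphenyl)propanal
Conditions: Rh(acac)(CO)2 (0.5 mol%), PPh3 (2 mol%), CO/H2 (1:1, 40 bar), toluene, 40 °C
Reagents that add atoms: carbon monoxide (4), [C-]#[O+]
Why: Rhodium-catalysed hydroformylation of styrenes favours the branched aldehyde through the benzylic rhodium alkyl at low temperature and high pressure; the labile stereocentre is racemic and is erased in step 3.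

Step 3
Reactants: 5 rac-2-(4-isopropyl-3,5-dimethoxyphenyl)propanal; 6 allyl alcohol
Product: 7 (2S)-2-(4-isopropyl-3,5-dimethoxyphenyl)-2-methylpent-4-enal
Conditions: Pd(PPh3)4 (3 mol%), TRIP (3 mol%, enantiomer chosen for the (S)-aldehyde), Ph2CHNH2 (40 mol%), 5 Å MS, toluene, 40 °C; then 2 M HCl
Reagents that add atoms: allyl alcohol (6), C=CCO
Why: Tsuji–Trost-type α-allylation of an α-branched aldehyde under combined enamine, chiral phosphoric acid and palladium catalysis; the racemic aldehyde converges through its enamine and the chiral phosphate counter-anion of the π-allylpalladium pair should set the quaternary centre.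

Step 4
Reactants: 7 (2S)-2-(4-isopropyl-3,5-dimethoxyphenyl)-2-methylpent-4-enal; 8 ethyl 2-(triphenylphosphoranylidene)propanoate
Product: 9 ethyl (2E,4R)-4-(4-isopropyl-3,5-dimethoxyphenyl)-2,4-dimethylhepta-2,6-dienoate
Conditions: toluene, 90 °C
Reagents that add atoms: ethyl 2-(triphenylphosphoranylidene)propanoate (8), CCOC(=O)C(C)=P(c1ccccc1)(c1ccccc1)c1ccccc1
Why: Wittig olefination with a stabilised α-methyl ylide is E-selective and tolerates the α-quaternary aldehyde, which cannot epimerise.

Step 5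
Reactants: 9 ethyl (2E,4R)-4-(4-isopropyl-3,5-dimethoxyphenyl)-2,4-dimethylhepta-2,6-dienoate
Product: 10 (2E,4R)-4-(4-isopropyl-3,5-dimethoxyphenyl)-2,4-dimethylhepta-2,6-dien-1-ol
Conditions: i-Bu2AlH (2.5 equiv), CH2Cl2, −78 °C; aq. potassium sodium tartrate
Reagents that add atoms: none
Why: DIBAL-H 1,2-reduction of an α,β-unsaturated ester gives the allylic alcohol and leaves the isolated alkene alone.

Step 6
Reactants: 10 (2E,4R)-4-(4-isopropyl-3,5-dimethoxyphenyl)-2,4-dimethylhepta-2,6-dien-1-ol; 11 trichloroethylene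
Product: 12 5-[(4R,5E)-7-{[(E)-1,2-dichloroethenyl]oxy}-4,6-dimethylhepta-1,5-dien-4-yl]-2-isopropyl-1,3-dimethoxybenzene
Conditions: KH (2.2 equiv), THF, 0 °C; then Cl2C=CHCl, 0 °C to rt
Reagents that add atoms: trichloroethylene (11), ClC=C(Cl)Cl
Why: Anti addition of the potassium alkoxide to dichloroacetylene, generated in situ by dehydrochlorination of trichloroethylene, is the standard entry to (E)-1,2-dichlorovinyl ethers as ynol ether precursors.

Step 7
Reactants: 12 5-[(4R,5E)-7-{[(E)-1,2-dichloroethenyl]oxy}-4,6-dimethylhepta-1,5-dien-4-yl]-2-isopropyl-1,3-dimethoxybenzene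
Product: 16 (3S,4R)-4-allyl-7-isopropyl-6,8-dimethoxy-4-methyl-3-(prop-1-en-2-yl)-3,4-dihydronaphthalen-1(2H)-one, via lithium acetylide 13 (not isolated), via allyl ethynyl ether 14 (not isolated), via aldoketene 15 (not isolated)
Conditions: n-BuLi (2.3 equiv), Et2O, −78 to −40 °C; 2,6-di-tert-butyl-4-methylpyridinium triflate (1.4 equiv) in CH2Cl2, −78 to −40 °C; then BF3·OEt2 (1.5 equiv), −78 to −20 °C; aq. NaHCO3
Reagents that add atoms: none
Why: Proposed new method: two equivalents of n-BuLi convert the dichlorovinyl ether by elimination and chlorine–lithium exchange into the lithium acetylide 13, and a hindered pyridinium acid liberates the allyl ethynyl ether 14, which should undergo the low-temperature [3,3]-sigmatropic shift known for allyl alkynyl ethers, bonding the alkyne terminus to the alkene carbon beside the quaternary centre, transposing the double bond into the isopropenyl group and leaving the aldoketene 15. BF3 then turns the ketene into an acylating agent that attacks the arene position ortho and para to the two methoxy groups, closing ring B as a six-membered ring in a 6-exo-dig sense on the ketene C=O (Friedel–Crafts acylation), and proton transfer gives the ketone. The closest known reaction types are the sigmatropic shift of allyl alkynyl ethers followed by intramolecular trapping of the ketene by O-nucleophiles or alkenes, and the Lewis-acid acylation of arenes by ketenes; their union on an arene tether is the new element. The CH(isopropenyl) stereocentre is set in the sigmatropic step by the neighbouring quaternary centre: allylic 1,3-strain places its methyl group in the plane of the trisubstituted alkene and the new bond forms anti to the aryl group, which puts isopropenyl cis to the allyl chain as the target requires. The step needs rearrangement to outrun ionisation of the acid-labile ynol ether (hence a non-nucleophilic proton source and BF3 only after the shift) and C-acylation to outrun ketene dimerisation or [2+2] addition to the allyl group (hence low temperature and the far more nucleophilic arene); regiochemistry is not at issue because the two free arene positions are equivalent.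

Step 8
Reactants: 16 (3S,4R)-4-allyl-7-isopropyl-6,8-dimethoxy-4-methyl-3-(prop-1-en-2-yl)-3,4-dihydronaphthalen-1(2H)-one; 17 hydrogen peroxide
Product: 19 (3S,4R)-4-(3-hydroxypropyl)-7-isopropyl-6,8-dimethoxy-4-methyl-3-(prop-1-en-2-yl)-3,4-dihydronaphthalen-1(2H)-one, via alkyldisiamylborane 18 (not isolated)
Conditions: disiamylborane (Sia2BH, 1.3 equiv, from BH3·THF and 2-methylbut-2-ene), THF, −10 to 0 °C; then 30% H2O2, 3 M NaOH, 0 °C
Reagents that add atoms: hydrogen peroxide (17), OO
Why: Hydroboration–oxidation with the bulky dialkylborane is anti-Markovnikov and should prefer the monosubstituted allyl alkene over the hindered 1,1-disubstituted isopropenyl group and the deactivated aryl ketone.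

Step 9
Reactants: 19 (3S,4R)-4-(3-hydroxypropyl)-7-isopropyl-6,8-dimethoxy-4-methyl-3-(prop-1-en-2-yl)-3,4-dihydronaphthalen-1(2H)-one; 20 water
Product: 22 3-[(1R,2S)-6-isopropyl-5,7-dimethoxy-1-methyl-4-oxo-2-(prop-1-en-2-yl)-1,2,3,4-tetrahydronaphthalen-1-yl]propanoic acid, via aldehyde 21 (not isolated)
Conditions: TEMPO (0.2 equiv), PhI(OAc)2 (2.5 equiv), MeCN/H2O (1:1), rt
Reagents that add atoms: water (20), O
Why: TEMPO/PhI(OAc)2 oxidation in aqueous acetonitrile takes a primary alcohol through the aldehyde hydrate to the acid and leaves alkene, ketone and dimethoxyarene alone.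

Step 10
Reactants: 22 3-[(1R,2S)-6-isopropyl-5,7-dimethoxy-1-methyl-4-oxo-2-(prop-1-en-2-yl)-1,2,3,4-tetrahydronaphthalen-1-yl]propanoic acid
Product: 23 3-[(1R,2S)-5,7-dihydroxy-6-isopropyl-1-methyl-4-oxo-2-(prop-1-en-2-yl)-1,2,3,4-tetrahydronaphthalen-1-yl]propanoic acid
Conditions: NaSEt (8 equiv), DMF, 130 °C, argon; then 1 M HCl, 0 °C
Reagents that add atoms: none
Why: Nucleophilic (SN2) O-demethylation by thiolate is fastest for methyl ethers ortho and para to an acyl group, which both are, and avoids the protic or Lewis acids that would attack the isopropenyl group.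

Step 11
Reactants: 23 3-[(1R,2S)-5,7-dihydroxy-6-isopropyl-1-methyl-4-oxo-2-(prop-1-en-2-yl)-1,2,3,4-tetrahydronaphthalen-1-yl]propanoic acid; 24 potassium nitrosodisulfonate
Product: 26 3-[(1R,2S)-5,7,8-trihydroxy-6-isopropyl-1-methyl-4-oxo-2-(prop-1-en-2-yl)-1,2,3,4-tetrahydronaphthalen-1-yl]propanoic acid (CNP0198818.2), via hydroxyquinone 25 (not isolated)
Conditions: (KSO3)2NO (2.5 equiv), KH2PO4 buffer, acetone/H2O, 0 °C to rt; then aq. Na2S2O4, EtOAc, argon
Reagents that add atoms: potassium nitrosodisulfonate (24), [K+].[K+].[O]N(S(=O)(=O)[O-])S(=O)(=O)[O-]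
Why: Teuber oxidation should oxygenate the only free ring position (ortho to one hydroxyl, para to the other) to the hydroxyquinone, and dithionite reduction of the quinone then gives the third phenol without touching ketone or alkene; the product is isolated under argon.

Compound list
1 | 4-isopropyl-3,5-dimethoxybenzaldehyde | O=Cc1cc(OC)c(C(C)C)c(OC)c1 | starting material
2 | methyltriphenylphosphonium bromide | C[P+](c1ccccc1)(c1ccccc1)c1ccccc1.[Br-] | starting material
3 | 5-ethenyl-2-isopropyl-1,3-dimethoxybenzene | C=Cc1cc(OC)c(C(C)C)c(OC)c1 | intermediate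
4 | carbon monoxide | [C-]#[O+] | starting material
5 | rac-2-(4-isopropyl-3,5-dimethoxyphenyl)propanal | CC(C=O)c1cc(OC)c(C(C)C)c(OC)c1 | intermediate
6 | allyl alcohol | C=CCO | starting material
7 | (2S)-2-(4-isopropyl-3,5-dimethoxyphenyl)-2-methylpent-4-enal | C=CC[C@@](C)(c1cc(OC)c(C(C)C)c(OC)c1)C=O | intermediate
8 | ethyl 2-(triphenylphosphoranylidene)propanoate | CCOC(=O)C(C)=P(c1ccccc1)(c1ccccc1)c1ccccc1 | starting material
9 | ethyl (2E,4R)-4-(4-isopropyl-3,5-dimethoxyphenyl)-2,4-dimethylhepta-2,6-dienoate | C=CC[C@@](C)(c1cc(OC)c(C(C)C)c(OC)c1)/C=C(\C)C(=O)OCC | intermediate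
10 | (2E,4R)-4-(4-isopropyl-3,5-dimethoxyphenyl)-2,4-dimethylhepta-2,6-dien-1-ol | C=CC[C@@](C)(c1cc(OC)c(C(C)C)c(OC)c1)/C=C(\C)CO | intermediate
11 | trichloroethylene | ClC=C(Cl)Cl | starting material
12 | 5-[(4R,5E)-7-{[(E)-1,2-dichloroethenyl]oxy}-4,6-dimethylhepta-1,5-dien-4-yl]-2-isopropyl-1,3-dimethoxybenzene | C=CC[C@@](C)(c1cc(OC)c(C(C)C)c(OC)c1)/C=C(\C)CO/C(Cl)=C\Cl | intermediate
13 | lithium acetylide of 14, (2-{[(2E,4R)-4-(4-isopropyl-3,5-dimethoxyphenyl)-2,4-dimethylhepta-2,6-dien-1-yl]oxy}ethynyl)lithium | C=CC[C@@](C)(c1cc(OC)c(C(C)C)c(OC)c1)/C=C(\C)COC#C[Li] | intermediate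
14 | 5-[(4R,5E)-7-(ethynyloxy)-4,6-dimethylhepta-1,5-dien-4-yl]-2-isopropyl-1,3-dimethoxybenzene | C=CC[C@@](C)(c1cc(OC)c(C(C)C)c(OC)c1)/C=C(\C)COC#C | intermediate
15 | (3S,4R)-4-(4-isopropyl-3,5-dimethoxyphenyl)-4-methyl-3-(prop-1-en-2-yl)hepta-1,6-dien-1-one (aldoketene) | O=C=C[C@@H](C(C)=C)[C@@](C)(CC=C)c1cc(OC)c(C(C)C)c(OC)c1 | intermediate
16 | (3S,4R)-4-allyl-7-isopropyl-6,8-dimethoxy-4-methyl-3-(prop-1-en-2-yl)-3,4-dihydronaphthalen-1(2H)-one | C=C(C)[C@@H]1CC(=O)c2c(OC)c(C(C)C)c(OC)cc2[C@]1(C)CC=C | intermediate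
17 | hydrogen peroxide | OO | starting material
18 | (3S,4R)-4-{3-[bis(3-methylbutan-2-yl)boranyl]propyl}-7-isopropyl-6,8-dimethoxy-4-methyl-3-(prop-1-en-2-yl)-3,4-dihydronaphthalen-1(2H)-one | C=C(C)[C@@H]1CC(=O)c2c(OC)c(C(C)C)c(OC)cc2[C@]1(C)CCCB(C(C)C(C)C)C(C)C(C)C | intermediate
19 | (3S,4R)-4-(3-hydroxypropyl)-7-isopropyl-6,8-dimethoxy-4-methyl-3-(prop-1-en-2-yl)-3,4-dihydronaphthalen-1(2H)-one | C=C(C)[C@@H]1CC(=O)c2c(OC)c(C(C)C)c(OC)cc2[C@]1(C)CCCO | intermediate
20 | water | O | starting material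
21 | 3-[(1R,2S)-6-isopropyl-5,7-dimethoxy-1-methyl-4-oxo-2-(prop-1-en-2-yl)-1,2,3,4-tetrahydronaphthalen-1-yl]propanal | C=C(C)[C@@H]1CC(=O)c2c(OC)c(C(C)C)c(OC)cc2[C@]1(C)CCC=O | intermediate
22 | 3-[(1R,2S)-6-isopropyl-5,7-dimethoxy-1-methyl-4-oxo-2-(prop-1-en-2-yl)-1,2,3,4-tetrahydronaphthalen-1-yl]propanoic acid | C=C(C)[C@@H]1CC(=O)c2c(OC)c(C(C)C)c(OC)cc2[C@]1(C)CCC(=O)O | intermediate
23 | 3-[(1R,2S)-5,7-dihydroxy-6-isopropyl-1-methyl-4-oxo-2-(prop-1-en-2-yl)-1,2,3,4-tetrahydronaphthalen-1-yl]propanoic acid | C=C(C)[C@@H]1CC(=O)c2c(O)c(C(C)C)c(O)cc2[C@]1(C)CCC(=O)O | intermediate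
24 | potassium nitrosodisulfonate | [K+].[K+].[O]N(S(=O)(=O)[O-])S(=O)(=O)[O-] | starting material
25 | 3-[(1R,2S)-7-hydroxy-6-isopropyl-1-methyl-4,5,8-trioxo-2-(prop-1-en-2-yl)-1,2,3,4,5,8-hexahydronaphthalen-1-yl]propanoic acid | C=C(C)[C@@H]1CC(=O)C2=C(C(=O)C(O)=C(C(C)C)C2=O)[C@]1(C)CCC(=O)O | intermediate
26 | 3-[(1R,2S)-5,7,8-trihydroxy-6-isopropyl-1-methyl-4-oxo-2-(prop-1-en-2-yl)-1,2,3,4-tetrahydronaphthalen-1-yl]propanoic acid (CNP0198818.2) | C=C(C)[C@@H]1CC(=O)c2c(O)c(C(C)C)c(O)c(O)c2[C@]1(C)CCC(=O)O | target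

Total step count: 11
Longest linear sequence: 11 steps (1 to 26)

Steps most likely to fail

Step 7. The sigmatropic shift may proceed with poor facial selectivity, because only the difference between methyl and allyl decides which group eclipses the alkene. The ketene may also be lost to dimerisation, or the ynol ether to acid-induced ionisation, before ring closure. The fallback uses known chemistry, sets out from 10 and comes back at 16. Alcohol 10 is acetylated (Ac2O, pyridine) to (2E,4R)-4-(4-isopropyl-3,5-dimethoxyphenyl)-2,4-dimethylhepta-2,6-dien-1-yl acetate F1. Ireland–Claisen rearrangement (LDA, Me3SiCl, THF, −78 °C to rt) passes through the O-trimethylsilyl ketene acetal F2 and trimethylsilyl (3S,4R)-4-(4-isopropyl-3,5-dimethoxyphenyl)-4-methyl-3-(prop-1-en-2-yl)hept-6-enoate F3, which acidic work-up hydrolyses to (3S,4R)-4-(4-isopropyl-3,5-dimethoxyphenyl)-4-methyl-3-(prop-1-en-2-yl)hept-6-enoic acid F4. The acid is converted with (COCl)2 and catalytic DMF into (3S,4R)-4-(4-isopropyl-3,5-dimethoxyphenyl)-4-methyl-3-(prop-1-en-2-yl)hept-6-enoyl chloride F5, and SnCl4 in CH2Cl2 at −78 °C closes the ring by Friedel–Crafts acylation to 16. Diastereomers would be separated at the acid or tetralone stage.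

Step 11. Radical oxidation of the acyl-deactivated resorcinol may be sluggish or unselective, and the hydroquinone may re-oxidise in air during isolation. The fallback sets out from 23 and comes back at 26 without a quinone. Elbs persulfate oxidation (K2S2O8, aq. NaOH, 0 °C to rt, argon) should attack the same free position and give 3-[(1R,2S)-5,7-dihydroxy-6-isopropyl-1-methyl-4-oxo-2-(prop-1-en-2-yl)-8-(sulfooxy)-1,2,3,4-tetrahydronaphthalen-1-yl]propanoic acid F6. Hydrolysis of the aryl sulfate with dilute HCl in aqueous dioxane, at the lowest temperature that turns it over, would give 26.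

Step 8. Chemoselectivity may be lost through hydroboration of the isopropenyl group or reduction of the ketone. The fallback sets out from 16 and comes back at 22, bypassing 19. Aldehyde-selective Wacker-type oxidation of the allyl group (PdCl2(PhCN)2, CuCl2, AgNO2, t-BuOH/MeNO2, O2, rt) would give aldehyde 21 directly. Pinnick oxidation (NaClO2, NaH2PO4, 2-methylbut-2-ene, t-BuOH/H2O) would then give 22.

Further compounds
F1 | step 7 | (2E,4R)-4-(4-isopropyl-3,5-dimethoxyphenyl)-2,4-dimethylhepta-2,6-dien-1-yl acetate | C=CC[C@@](C)(c1cc(OC)c(C(C)C)c(OC)c1)/C=C(\C)COC(C)=O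
F2 | step 7 | 5-[(4R,5E)-4,6-dimethyl-7-({1-[(trimethylsilyl)oxy]ethenyl}oxy)hepta-1,5-dien-4-yl]-2-isopropyl-1,3-dimethoxybenzene (O-trimethylsilyl ketene acetal) | C=CC[C@@](C)(c1cc(OC)c(C(C)C)c(OC)c1)/C=C(\C)COC(=C)O[Si](C)(C)C
F3 | step 7 | trimethylsilyl (3S,4R)-4-(4-isopropyl-3,5-dimethoxyphenyl)-4-methyl-3-(prop-1-en-2-yl)hept-6-enoate | C[Si](C)(C)OC(=O)C[C@@H](C(C)=C)[C@@](C)(CC=C)c1cc(OC)c(C(C)C)c(OC)c1
F4 | step 7 | (3S,4R)-4-(4-isopropyl-3,5-dimethoxyphenyl)-4-methyl-3-(prop-1-en-2-yl)hept-6-enoic acid | OC(=O)C[C@@H](C(C)=C)[C@@](C)(CC=C)c1cc(OC)c(C(C)C)c(OC)c1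
F5 | step 7 | (3S,4R)-4-(4-isopropyl-3,5-dimethoxyphenyl)-4-methyl-3-(prop-1-en-2-yl)hept-6-enoyl chloride | ClC(=O)C[C@@H](C(C)=C)[C@@](C)(CC=C)c1cc(OC)c(C(C)C)c(OC)c1
F6 | step 11 | 3-[(1R,2S)-5,7-dihydroxy-6-isopropyl-1-methyl-4-oxo-2-(prop-1-en-2-yl)-8-(sulfooxy)-1,2,3,4-tetrahydronaphthalen-1-yl]propanoic acid | C=C(C)[C@@H]1CC(=O)c2c(O)c(C(C)C)c(O)c(OS(=O)(=O)O)c2[C@]1(C)CCC(=O)O
F0 | step 8 | none | none
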